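I started from a count that no rate can alter, provided each E costs one Z: E, with anything else Z turns into, stays under the Z ceiling, 50.0% in noon and autumn, meaning the Z charged as a fraction of the L and D together charged.

| flask | L | D | Z | G | temperature | remark | time |
|---|---|---|---|---|---|---|---|
| elm | 0.35 M | 0.35 M | 0.71 M | 0.35 mM | −22 °C | run made earlier |  |
| oak | 0.53 M | 0.53 M | 0.71 M | 0.35 mM | −6 °C | run made earlier |  |
| noon | 0.71 M | 0.71 M | 0.710 M | 0.35 mM | −30 °C |  | 40 h |
| autumn | 0.71 M | 0.71 M | 0.710 M | 0.35 mM | 0 °C |  | 40 h |

| run | time / h | E / % | L / % |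
|---|---|---|---|
| elm | 3.00 | 46.0 | 6.0 |
| elm | 5.00 | 49.2 | 1.6 |
| elm | 8.00 | 49.9 | 1.7 |
| elm | 15.0 | 51.7 | 0 |
| elm | 25.0 | 51.6 | 1.0 |
| elm | 40.0 | 50.4 | 2.0 |
| oak | 1.00 | 41.5 | 8.5 |
| oak | 1.50 | 46.3 | 5.9 |
| oak | 2.50 | 49.2 | 3.3 |
| oak | 5.00 | 51.2 | 2.4 |
| oak | 8.00 | 52.2 | 1.4 |
| oak | 12.0 | 52.5 | 0.9 |

(scatter of a reading: 1 percentage point)

- G is single-handed; L and D are mirror images of each other, charged as a racemate, each of them at the stated concentration

- the best flask by amount of E, in percent of the L and D together charged; "all alike" if 1.5 percentage points covers them all (noon / autumn / all alike)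
- amount of E at the end, in percent of the L and D together charged, noon
- amount of E at the end, in percent of the L and D together charged, autumn

Elm's ceiling was 101% and oak's 67.0%, and the highest E read was 52.5% in oak, so neither run came near its ceiling. In noon and autumn, Z is charged equal to L, so I took Z as the limiting reagent and made a rough estimate: if Z went to L and nowhere else, and L gained nothing from D, the fraction of L left would be the reciprocal of one plus a·t, where a is the pace per hour at full Z charge. I read a from the first L reading of each run, taking a rate proportional to the product of L and Z: 1.02 /h at −22 °C and 3.18 /h at −6 °C. Taking ln a as straight in temperature, I got 0.578 /h for noon and 4.87 /h for autumn. The ceiling times the fraction consumed then gave E of 47.9% in noon and 49.7% in autumn, a gap of 1.8 percentage points.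

The weak link was the assumption that Z goes to L and nowhere else: the runs read E and L but not Z, so I had no reading of where Z went. So I reforged the two numbers as estimates that were probably too high, and a side loss in autumn of 0.32 points beyond noon's would erase the lead.

The forecast gave 47% for noon and 49.3% for autumn, both lower than my figures, and named autumn: “Autumn is the likely best, but the margin is modest.”

The simulation gives 46.8% in noon and 46.4% in autumn, so the answer is all alike.

    2 Z → Q (k = 4.07 × 10⁻⁵ /M/s, Ea = 61.0 kJ/mol)
    Z + G + L → G + E (k = 5.55 /M²/s, Ea = 38.0 kJ/mol)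
    L ⇌ D (k = 1.02 × 10⁻⁵ /s, Ea = 101 kJ/mol)
    Z + G + D → G + X (k = 0.0976 /M²/s, Ea = 42.0 kJ/mol)
    (constants at 0 °C)

Autumn has Z at 0% of its charge and Q at 0.0117 M, which at two Z each is 1.65% of the L and D charged, while noon loses less, 1.30%, to Q and unused Z together, and the activation energy of the step to Q stands 23.0 kJ/mol above that of the L step. With 0.18 M of Z, a neighbour flask otherwise like noon has a ceiling of 12.7% and holds E at 12.5% and X at 0.202%.

All runs stem from a simulated flask on assumed constants; scatter was added.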